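(The earlier runs and the new flask are calculated with constants of no real substance, noise included.)

J is the enzyme in the dusk flask, and I want two factors on its rate at 5.0% conversion: one with G doubled, one with J at 0.50 µM.

| setting | dusk | summer | flask |
|---|---|---|---|
| X | 5.0 × 10⁻⁴ M | 5.0 × 10⁻⁴ M | 5.0 × 10⁻⁴ M |
| G | 1 mM | 0.67 mM | 1.00 mM |
| J | 0.050 µM | 0.050 µM | 0.050 µM |
| remark | the very flask that is asked about, followed so far | run made earlier |  |

- dusk (time / s: E / %, X / %): 10.0: 14.3, 85.7; 12.0: 16.2, 83.5; 20.0: 23.7, 76.8; 25.0: 28.0, 72.4; 30.0: 30.3, 69.7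
- summer (time / s: E / %, X / %): 10.0: 17.5, 82.8; 15.0: 22.4, 76.1; 30.0: 35.4, 65.7; 50.0: 39.2, 61.2; 60.0: 39.8, 60.6; 80.0: 41.1, 59.5; 120: 41.6, 59.6

(scatter of a reading: 0.5 percentage points)

- factor on the rate of making E when 5.0% of the X are converted if G is charged twice over
- factor on the rate when 5.0% of the X are converted if J is charged at 0.50 µM instead

- no earlier run changes the charge of J; that part of a forecast is a guess

I work with the fraction of X left. Two runs standing at the same fraction left have covered the same stretch of X, so the inverse of their clock ratio is a rate ratio averaged over that stretch. The dusk run has 76.8% left at 20.0 s and the summer run 76.1% at 15.0 s, a gap of 0.7 percentage points; the E readings at those points, 23.7% and 22.4%, lean the other way, so I treat the two points as level.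

Which inputs must be good? The J charge is the same in both runs, so that factor stays a guess: simple proportion, 10.0. The clocks matter. Near that point, 0.5 points of scatter is worth 0.551 s of clock, taking the dusk pace for both runs, and on the summer clock that moves the factor for doubled G to 0.647.

The stretch exponent, the logarithm of the clock ratio at equal fraction left over the logarithm of the G ratio, comes to 0.718. Carried on trust to doubled G and to 5.0% conversion, it gives a rate factor of 0.608.

The forecast says 0.6 and 10, on an apparent order in G of about minus 0.7, “with large uncertainty”.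

The dusk flask gives 0.603 and 10.0, against my 0.608 and 10.0.

    X + J ⇌ Z (K = 2100 M⁻¹, k = 8.37 × 10⁷ M⁻¹ s⁻¹)
    Z ⇌ J + E (K = 3.30 × 10⁻⁴ M, k = 958 s⁻¹)
    G + J ⇌ D (K = 3900 M⁻¹, k = 1.03 × 10⁸ M⁻¹ s⁻¹)
    D → J + Q (k = 188 s⁻¹)

With G doubled, the time to that conversion grows by a factor of 1.66, and the stretch exponent gives 1.64 for that flask. In the dusk flask at 1.07 min, J enters the step from G + J to D 2.5 times as fast as the step from X + J to Z, forward rates alone. At 1.25 min, D, the resting state there, is 56.9% of the catalyst, against 26.4% J and 16.6% Z.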